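**Retrosynthetic overview**
1. The C–C single bond between the two CH carbons in the middle of the (E,E)-diene is cut, and the vinylic methyl group is cut off with it. Three components remain: a 4-ethynylcyclohexane (ring half), trimethylaluminium (the methyl carbon) and an (E)-iodoalkene (chain half).
2. Enabling feature: the ring-side CH of that bond is double-bonded to a carbon bearing only CH3 and ring carbon C4 of the cyclohexane. This 2-methylalk-1-enyl unit is the retron of syn methylmetalation of a terminal alkyne. The chain-side CH belongs to an E-CH=CH next to the fully substituted carbinol carbon, the retron of alkyne hydrozirconation.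
3. Ring half: the only ring, the cyclohexane, is never closed because it is bought with (S)-limonene. C4 steers a diaxial epoxide hydrolysis (C1, C2), bromide then inverts C2, and the isopropenyl group is cut down to ethynyl.
4. Chain half: Sharpless epoxidation of geraniol sets the tertiary carbinol. Epoxy chloride to alkynol, silylation and hydrozirconation–iodination follow.
5. After the union only two silyl ethers have to be removed.

Key step: step 13

Remark on the chemistry: ring atoms are numbered as in p-menthane (C1 carbinol carbon, C2 bromine-bearing carbon, C4 side-chain carbon). In the target Br and OH are cis (Br, CH3 and side chain equatorial, OH axial), so anti bromohydrin formation from the ring alkene cannot be used. (S)-(−)-Limonene and geraniol are taken as commercial in high enantiomeric and geometric purity.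

Step 1
Reactants: 1 (S)-(−)-limonene
Product: 2 (4S)-limonene 1,2-oxide, mixture of both epoxide diastereomers
Conditions: mCPBA (1.0 equiv), NaHCO3, CH2Cl2, 0 °C
Reagents that add atoms: mCPBA, OOC(=O)c1cccc(Cl)c1
Why: Prilezhaev epoxidation should pick the electron-richer trisubstituted ring alkene over the 1,1-disubstituted isopropenyl group, and the missing facial selectivity is harmless because both epoxides converge in step 2.

Step 2
Reactants: 2 (4S)-limonene 1,2-oxide
Product: 3 (1R,2R,4S)-1-methyl-4-(prop-1-en-2-yl)cyclohexane-1,2-diol (trans, both OH axial)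
Conditions: dilute aq H2SO4, THF, 0 °C
Reagents that add atoms: water, O
Why: Acid-catalysed trans-diaxial epoxide hydrolysis (Fürst–Plattner rule) with the isopropenyl group equatorial should send water to C1 of the epoxide whose oxygen is trans to the side chain and to C2 of the other one, so both give the same diol with C1–OH cis (1R) and C2–OH trans (2R) to the C4 side chain.

Step 3
Reactants: 3 diaxial diol
Product: 4 (1R,2R,4S)-1-hydroxy-p-menth-8-en-2-yl chloromethanesulfonate
Conditions: ClCH2SO2Cl, pyridine, CH2Cl2, 0 °C
Reagents that add atoms: chloromethanesulfonyl chloride, ClCS(=O)(=O)Cl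
Why: Sulfonylation should be selective for the secondary over the tertiary alcohol and installs a leaving group far more reactive than a mesylate without touching any stereocentre.

Step 4
Reactants: 4 hydroxy chloromethanesulfonate
Product: 5 (1R,2R,4S)-1-(triethylsilyloxy)-p-menth-8-en-2-yl chloromethanesulfonate
Conditions: TESOTf, 2,6-lutidine, CH2Cl2, −78 to 0 °C
Reagents that add atoms: triethylsilyl triflate, CC[Si](CC)(CC)OS(=O)(=O)C(F)(F)F
Why: Silyl triflate silylation caps the hindered tertiary alcohol under weakly basic conditions, so the antiperiplanar oxygen cannot close an epoxide onto C2 in step 5 and cannot be metalated in steps 7 and 13.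

Step 5
Reactants: 5 silylated chloromethanesulfonate
Product: 6 triethyl{[(1R,2S,4S)-2-bromo-1-methyl-4-(prop-1-en-2-yl)cyclohexyl]oxy}silane
Conditions: LiBr (5 equiv), DMF, 50 °C
Reagents that add atoms: lithium bromide, [Li+].[Br-]
Why: SN2 displacement of the axial sulfonate by the weakly basic bromide ion should proceed with clean inversion, turning 2R (oxygen trans to C1–O) into 2S with bromine equatorial and cis to C1–O, the relationship the target needs.

Step 6
Reactants: 6 bromo silyl ether with isopropenyl group
Product: 7 1-[(1S,3S,4R)-3-bromo-4-methyl-4-(triethylsilyloxy)cyclohexyl]ethan-1-one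
Conditions: O3, CH2Cl2, −78 °C; Me2S, −78 °C to rt
Reagents that add atoms: ozone, [O-][O+]=O
Why: Ozonolysis with reductive work-up cleaves the only alkene left to the methyl ketone, while the silyl ether, the alkyl bromide and the three stereocentres are inert.

Step 7
Reactants: 7 methyl ketone
Product: 9 {[(1R,2S,4S)-2-bromo-4-ethynyl-1-methylcyclohexyl]oxy}triethylsilane, via enol diethyl phosphate 8 (not isolated)
Conditions: LiN(iPr)2 (1.1 equiv), THF, −78 °C; ClP(O)(OEt)2, −78 °C to rt; LiN(iPr)2 (2.3 equiv), −78 to 0 °C; H2O
Reagents that add atoms: diethyl chlorophosphate, CCOP(=O)(Cl)OCC (its atoms stay in 8 only and are lost again in 9)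
Why: Kinetic deprotonation at CH3, O-phosphorylation and E2 elimination of the enol phosphate is the standard methyl ketone to terminal alkyne conversion; C4 is not deprotonated under kinetic control, and the equatorial C–Br bond has no antiperiplanar C–H bond for dehydrobromination.

Step 8
Reactants: 10 geraniol
Product: 11 (2S,3S)-2,3-epoxygeraniol
Conditions: Ti(OiPr)4 (5 mol %), L-(+)-diethyl tartrate (7 mol %), t-BuOOH, 4 Å molecular sieves, CH2Cl2, −20 °C
Reagents that add atoms: tert-butyl hydroperoxide, CC(C)(C)OO
Why: Sharpless asymmetric epoxidation acts only on the allylic alcohol alkene, and the L-(+)-tartrate complex delivers oxygen to the face that gives the (2S,3S)-epoxide, whose C3–O bond becomes the (S)-tertiary carbinol of the target.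

Step 9
Reactants: 11 epoxygeraniol
Product: 12 (2S,3R)-3-(chloromethyl)-2-methyl-2-(4-methylpent-3-en-1-yl)oxirane
Conditions: PPh3, CCl4, NaHCO3, reflux
Reagents that add atoms: tetrachloromethane, ClC(Cl)(Cl)Cl
Why: The Appel chlorination replaces the primary hydroxyl group under neutral conditions without opening the epoxide; the descriptor at the CH carbon changes only because the priorities change.

Step 10
Reactants: 12 epoxy chloride
Product: 13 (S)-3,7-dimethyloct-6-en-1-yn-3-ol
Conditions: n-BuLi (3.2 equiv), THF, −40 °C; H2O
Reagents that add atoms: none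
Why: Base-induced double elimination of a 2,3-epoxy chloride (deprotonation at CH2Cl with epoxide opening, then dehydrochlorination) gives the propargylic alcohol, and the C–O bond at the fully substituted carbon is never broken, so its configuration is kept.

Step 11
Reactants: 13 alkynol
Product: 14 triethyl{[(3S)-3,7-dimethyloct-6-en-1-yn-3-yl]oxy}silane
Conditions: TESOTf, 2,6-lutidine, CH2Cl2, −78 to 0 °C
Reagents that add atoms: triethylsilyl triflate, CC[Si](CC)(CC)OS(=O)(=O)C(F)(F)F
Why: Silyl triflate silylation of the tertiary propargylic alcohol removes the acidic proton that would consume hydride in step 12 and organometal in step 13.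

Step 12
Reactants: 14 silylated alkynol
Product: 16 {[(1E,3S)-1-iodo-3,7-dimethylocta-1,6-dien-3-yl]oxy}triethylsilane, via alkenylzirconocene chloride 15 (not isolated)
Conditions: Cp2Zr(H)Cl (1.4 equiv), THF, rt, dark; I2 (1.3 equiv), 0 °C
Reagents that add atoms: Cp2Zr(H)Cl, [H][Zr](Cl)(C1C=CC=C1)C1C=CC=C1 (metal fragment stays in 15 only); iodine, [I][I]
Why: Hydrozirconation adds H and Zr syn to the terminal alkyne with the metal on the unhindered terminal carbon and leaves the trisubstituted alkene alone, and iodinolysis with retention fixes the E-iodoalkene.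

Step 13
Reactants: 9 ring alkyne; 17 trimethylaluminium; 16 (E)-iodoalkene
Product: 19 bis(triethylsilyl) ether of the target, via alkenyl(dimethyl)alane 18 (not isolated)
Conditions: 9, Me3Al (2 equiv), Cp2ZrCl2 (25 mol %), CH2Cl2, 0 °C to rt; volatiles removed in vacuo; THF, ZnCl2 (30 mol %), Pd(PPh3)4 (5 mol %), 16, rt
Reagents that add atoms: trimethylaluminium, C[Al](C)C
Why: Cp2ZrCl2 and Me3Al form a methylzirconocene–aluminate pair that adds methyl and metal syn across the alkyne of 9, with the metal going to the unsubstituted carbon because the other alkyne carbon carries the branched ring carbon C4, and exchange of zirconium for aluminium gives the (E)-2-methylalkenylalane 18 and returns the catalyst. After removal of excess Me3Al, zerovalent palladium inserts into the C(sp2)–I bond of 16, ZnCl2 shuttles the alkenyl group from aluminium to palladium, and reductive elimination forms the bond between the two CH carbons of the diene with retention at both partners. The closest known reaction type is the one-pot Negishi carboalumination followed by palladium–zinc co-catalysed alkenyl–alkenyl cross-coupling, established for methyl-branched (E,E)-dienes of terpenoids. No ring is closed and no stereocentre is created; the operation makes the vinylic C–CH3 bond, the trisubstituted E double bond (controlled by syn addition plus regiochemistry) and the diene bond, while the E geometry of 16 and all four stereocentres are carried through. The step needs the alkyne to react in preference to C–Br and the silyl ethers, and the alkenyl iodide in preference to the secondary alkyl bromide; the first is secured by the unactivated equatorial bromide and by capping both oxygens, so that no aluminium alkoxide sits next to C–Br to trigger a semipinacol shift, and the second by the much faster insertion of Pd(PPh3)4 into C(sp2)–I. The trisubstituted prenyl alkene is inert to both metals.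

Step 14
Reactants: 19 bis(triethylsilyl) ether
Product: 20 (1R,2S,4S)-2-bromo-4-[(2E,4E,6S)-6-hydroxy-6,10-dimethylundeca-2,4,9-trien-2-yl]-1-methylcyclohexan-1-ol (target)
Conditions: TBAF (3 equiv), AcOH (3 equiv), THF, 0 °C to rt
Reagents that add atoms: none
Why: Fluoride-mediated desilylation buffered with acetic acid frees both tertiary alcohols without acid that would ionise the dienyl carbinol and without free alkoxide that could start a ring contraction of the cis-bromohydrin.

**Compound list**
1 | (S)-(−)-limonene | CC(=C)[C@H]1CCC(C)=CC1 | starting material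
2 | (4S)-limonene 1,2-oxide, both epoxide diastereomers | CC(=C)[C@H]1CCC2(C)OC2C1 | intermediate
3 | (1R,2R,4S)-1-methyl-4-(prop-1-en-2-yl)cyclohexane-1,2-diol | CC(=C)[C@H]1CC[C@@](C)(O)[C@H](O)C1 | intermediate
4 | (1R,2R,4S)-1-hydroxy-p-menth-8-en-2-yl chloromethanesulfonate | CC(=C)[C@H]1CC[C@@](C)(O)[C@H](OS(=O)(=O)CCl)C1 | intermediate
5 | (1R,2R,4S)-1-(triethylsilyloxy)-p-menth-8-en-2-yl chloromethanesulfonate | CC(=C)[C@H]1CC[C@@](C)(O[Si](CC)(CC)CC)[C@H](OS(=O)(=O)CCl)C1 | intermediate
6 | triethyl{[(1R,2S,4S)-2-bromo-1-methyl-4-(prop-1-en-2-yl)cyclohexyl]oxy}silane | CC(=C)[C@H]1CC[C@@](C)(O[Si](CC)(CC)CC)[C@@H](Br)C1 | intermediate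
7 | 1-[(1S,3S,4R)-3-bromo-4-methyl-4-(triethylsilyloxy)cyclohexyl]ethan-1-one | CC(=O)[C@H]1CC[C@@](C)(O[Si](CC)(CC)CC)[C@@H](Br)C1 | intermediate
8 | 1-[(1S,3S,4R)-3-bromo-4-methyl-4-(triethylsilyloxy)cyclohexyl]ethenyl diethyl phosphate | C=C(OP(=O)(OCC)OCC)[C@H]1CC[C@@](C)(O[Si](CC)(CC)CC)[C@@H](Br)C1 | intermediate
9 | {[(1R,2S,4S)-2-bromo-4-ethynyl-1-methylcyclohexyl]oxy}triethylsilane | C#C[C@H]1CC[C@@](C)(O[Si](CC)(CC)CC)[C@@H](Br)C1 | intermediate
10 | geraniol | CC(C)=CCC/C(C)=C/CO | starting material
11 | (2S,3S)-2,3-epoxygeraniol | CC(C)=CCC[C@]1(C)O[C@H]1CO | intermediate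
12 | (2S,3R)-3-(chloromethyl)-2-methyl-2-(4-methylpent-3-en-1-yl)oxirane | CC(C)=CCC[C@]1(C)O[C@H]1CCl | intermediate
13 | (S)-3,7-dimethyloct-6-en-1-yn-3-ol | CC(C)=CCC[C@](C)(O)C#C | intermediate
14 | triethyl{[(3S)-3,7-dimethyloct-6-en-1-yn-3-yl]oxy}silane | CC(C)=CCC[C@](C)(O[Si](CC)(CC)CC)C#C | intermediate
15 | chloro[(1E,3S)-3,7-dimethyl-3-(triethylsilyloxy)octa-1,6-dien-1-yl]zirconocene | CC(C)=CCC[C@](C)(O[Si](CC)(CC)CC)/C=C/[Zr](Cl)(C1C=CC=C1)C1C=CC=C1 | intermediate
16 | {[(1E,3S)-1-iodo-3,7-dimethylocta-1,6-dien-3-yl]oxy}triethylsilane | CC(C)=CCC[C@](C)(O[Si](CC)(CC)CC)/C=C/I | intermediate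
17 | trimethylaluminium | C[Al](C)C | starting material
18 | {(1E)-2-[(1S,3S,4R)-3-bromo-4-methyl-4-(triethylsilyloxy)cyclohexyl]prop-1-en-1-yl}dimethylalane | C[Al](C)/C=C(\C)[C@H]1CC[C@@](C)(O[Si](CC)(CC)CC)[C@@H](Br)C1 | intermediate
19 | bis(triethylsilyl) ether of the target | CC(C)=CCC[C@](C)(O[Si](CC)(CC)CC)/C=C/C=C(\C)[C@H]1CC[C@@](C)(O[Si](CC)(CC)CC)[C@@H](Br)C1 | intermediate
20 | (1R,2S,4S)-2-bromo-4-[(2E,4E,6S)-6-hydroxy-6,10-dimethylundeca-2,4,9-trien-2-yl]-1-methylcyclohexan-1-ol | CC(C)=CCC[C@](C)(O)/C=C/C=C(\C)[C@H]1CC[C@@](C)(O)[C@@H](Br)C1 | target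

Total step count: 14. Longest linear sequence: 9 (steps 1–7, 13, 14).

**Steps most likely to fail**

Step 5. E2 elimination of the axial sulfonate with the antiperiplanar axial hydrogen at C3 may outrun substitution, and backside attack is slow beside the fully substituted C1.
- The fallback sets out from diol 3 and comes back at ketone 7.
- Diol 3 is closed with SOCl2 and Et3N to the trans-fused cyclic sulfite F1.
- RuCl3 (catalytic) with NaIO4 oxidises sulfur and at the same time cleaves the isopropenyl group, giving the cyclic sulfate methyl ketone F2.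
- In this temporary ring both C–O bonds are equatorial, so no C–H bond is antiperiplanar to the leaving group, and the tertiary oxygen is tied up.
- LiBr opens F2 at the secondary carbon with inversion to the lithium sulfate monoester F3. The syn-axial acetyl group in the ring-flipped chair may slow this opening.
- Aqueous H2SO4 in THF hydrolyses F3 to the bromohydrin ketone F4, and TESOTf with 2,6-lutidine gives 7.

Step 7. The amide base may attack the bromide-bearing ring (dehydrobromination after ring inversion), or the enolate may equilibrate and scramble C4.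
- The fallback sets out from ketone 7 and comes back at 19, avoiding the alkyne altogether.
- A boron–Wittig olefination of 7 with CH2(Bpin)2 and lithium 2,2,6,6-tetramethylpiperidide in THF should give the (E)-alkenyl pinacol boronate F5. Boron ends trans to the larger ring substituent, and any minor geometric isomer is removed by chromatography.
- Suzuki–Miyaura coupling of F5 with iodide 16 (Pd(dppf)Cl2, aqueous K3PO4, THF, rt) then forms the same diene bond.

Step 13. Transfer of the hindered alkenyl group from aluminium to palladium may be slow, so that protodemetalation, methyl transfer and homocoupling of the iodide compete. Long contact with Lewis acidic aluminium may also ionise the C–Br bond.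
- The fallback sets out from alkyne 9 and comes back at 19 with the polarity of the partners reversed.
- The carboalumination mixture containing 18 is quenched at low temperature with iodine to give the isolable (E)-alkenyl iodide F6.
- Alkenylzirconocene 15, made from 14 as in step 12, is then coupled with F6 under Pd(PPh3)4 and ZnCl2 in THF (Negishi coupling).

**Further compounds**
F1 | step 5 | trans-fused cyclic sulfite of diol 3 (mixture at sulfur) | CC(=C)[C@H]1CC[C@@]2(C)OS(=O)O[C@@H]2C1
F2 | step 5 | cyclic sulfate of (1R,2R,4S)-4-acetyl-1-methylcyclohexane-1,2-diol | CC(=O)[C@H]1CC[C@@]2(C)OS(=O)(=O)O[C@@H]2C1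
F3 | step 5 | lithium (1R,2S,4S)-4-acetyl-2-bromo-1-methylcyclohexyl sulfate | CC(=O)[C@H]1CC[C@@](C)(OS(=O)(=O)[O-])[C@@H](Br)C1.[Li+]
F4 | step 5 | 1-[(1S,3S,4R)-3-bromo-4-hydroxy-4-methylcyclohexyl]ethan-1-one | CC(=O)[C@H]1CC[C@@](C)(O)[C@@H](Br)C1
F5 | step 7 | (E)-2-[(1S,3S,4R)-3-bromo-4-methyl-4-(triethylsilyloxy)cyclohexyl]prop-1-en-1-ylboronic acid pinacol ester | CC1(C)OB(/C=C(\C)[C@H]2CC[C@@](C)(O[Si](CC)(CC)CC)[C@@H](Br)C2)OC1(C)C
F6 | step 13 | {[(1R,2S,4S)-2-bromo-4-[(1E)-1-iodoprop-1-en-2-yl]-1-methylcyclohexyl]oxy}triethylsilane | I/C=C(\C)[C@H]1CC[C@@](C)(O[Si](CC)(CC)CC)[C@@H](Br)C1
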